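The numbering is guaiane numbering. Everything rests on cutting C4–C5. This is the ring A (cyclopentane) bond inside the aldol retron C4(OH)–C5–C6(O), which ties ring A to ring B (cycloheptane). (R)-Carvone already holds C1–C6, C9, C10, C14 and C15. Its cyclohexene is cleaved between C4 and C6 to an acyclic 5-acetoxy-6-oxoheptanal, and a D-proline-catalysed 5-enolexo aldol addition re-stitches it at C4–C5. This one operation closes ring A, sets the C4 carbinol and C5, fixes the trans C1/C5 relationship of the later ring fusion, and frees the C6 aldehyde. A syn-aldol with an isovaleryl unit and a type 2 carbonyl-ene closure (C8–C9) then build ring B.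

Key step: step 4

Remark on numbering, faces and reading of the structure: C1/C5 are the ring-fusion carbons, C4 is the carbinol carbon with methyl C15, C7 carries the isopropyl group, and C10=C14H2 is the exocyclic alkene. α is the face of H5, 4-OH, 6-OAc and 8-OAc. β is the face of H1, C15, 3-OAc and the isopropyl group. The SMILES is read as the trans-fused (1S,3S,4S,5S,6S,7R,8S) isomer. The same locants are used for all precursors. Compounds 1, 9, 10 and D-proline are taken as catalogue chemicals.

Step 1
Reactants: 1 (R)-(−)-carvone
Product: 2 (1R,4R,6R)-1-methyl-4-(prop-1-en-2-yl)-7-oxabicyclo[4.1.0]heptan-2-one (carvone oxide; oxirane on the β face, trans to the isopropenyl group)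
Conditions: 30% H2O2, NaOH (cat.), MeOH, −10 to 0 °C
Reagents that add atoms: hydrogen peroxide, OO
Why: Weitz–Scheffer nucleophilic epoxidation, in which hydroperoxide adds only to the electron-poor C4=C6 enone bond (the isopropenyl group is untouched), axially and anti to the C1 isopropenyl group, so one oxirane diastereomer should form; its configuration steers step 2 and is erased in step 3.

Step 2
Reactants: 2 carvone oxide
Product: 4 epoxy acetate (3β-OAc cis to the oxirane oxygen; trans to isopropenyl), via lithium alkoxide 3 (not isolated)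
Conditions: Li[HB(s-Bu)3] (L-Selectride), THF, −78 °C; then Ac2O, DMAP (cat.), −78 °C to rt; pH 7 buffer/H2O2 work-up
Reagents that add atoms: acetic anhydride, CC(=O)OC(C)=O
Why: Diastereoselective ketone reduction with in-flask O-acylation, in which the bulky hydride attacks C3=O from the α face (equatorial trajectory and Felkin–Anh attack anti to the adjacent oxirane C–O bond), setting the axial 3β-oxygen trans to the isopropenyl group, and the alkoxide is trapped as the acetate that the target keeps.

Step 3
Reactants: 4 epoxy acetate
Product: 6 (3S,5S)-5-acetoxy-6-oxo-3-(prop-1-en-2-yl)heptanal, via trans-diaxial diol 5 (not isolated)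
Conditions: H5IO6, THF/H2O, 0 °C to rt
Reagents that add atoms: water, O
Why: Oxirane hydrolysis followed by Malaprade glycol cleavage in one flask; only the C4–C6 bond carries two free oxygen functions (C3–O is masked as acetate, and the isopropenyl group is inert to periodic acid), so the six-membered ring opens to the C4 methyl ketone and the C6 aldehyde with C1 and C3 untouched.

Step 4
Reactants: 6 (3S,5S)-5-acetoxy-6-oxo-3-(prop-1-en-2-yl)heptanal
Product: 8 (1S,2S,3R,4S)-3-formyl-2-hydroxy-2-methyl-4-(prop-1-en-2-yl)cyclopentyl acetate, via proline enamine 7 (not isolated)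
Conditions: D-proline (20–30 mol %), CH2Cl2 (or DMF), 0 °C to rt
Reagents that add atoms: none
Why: D-Proline condenses with the unhindered C6 aldehyde to the (E)-enamine 7, whose C5 attacks the C4 ketone (made more electrophilic by the α-acetoxy group) while the carboxylic acid protonates the developing alkoxide, and hydrolysis then releases 8 and the catalyst. The closest known reaction type is the proline-catalysed intramolecular enolexo aldol addition of dicarbonyl compounds, which stops at the tertiary ketol as in Hajos–Parrish ketol formation. Ring A closes in the 5-(enolexo)-exo-trig mode. C5 is set by the enamine face that the D-catalyst opens, which is also the face that places the formyl carbon trans to the pseudo-equatorial isopropenyl group on C1. C4 is set by the hydrogen-bonded chair-like Houk–List transition state, which holds the ketone oxygen next to the enamine nitrogen and anti to C1, giving OH α and trans to CHO with the methyl group β and pseudo-axial. The step needs aldehyde-donor/ketone-acceptor chemoselectivity (secured by the much faster enamine formation at the aldehyde and by the slower 7-membered or quaternary-carbon alternatives) and addition under kinetic control rather than condensation (mild bifunctional catalyst, low temperature).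

Step 5
Reactants: 9 (S)-4-benzyl-1,3-thiazolidine-2-thione; 10 3-methylbutanoyl chloride
Product: 11 (S)-4-benzyl-3-(3-methylbutanoyl)-1,3-thiazolidine-2-thione
Conditions: Et3N, DMAP (cat.), CH2Cl2, 0 °C to rt
Reagents that add atoms: none
Why: Simple N-acylation of the auxiliary, which brings in C7, C8 and C11–C13 without touching its stereocenter.

Step 6
Reactants: 8 ring A hydroxy aldehyde; 11 N-isovaleryl thiazolidinethione
Product: 13 Evans-syn aldol adduct (6R,7S; free 4α-OH and 6α-OH; C8 as N-acyl thiazolidinethione), via titanium enolate 12 (not isolated)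
Conditions: 11 (1.5 equiv), TiCl4, i-Pr2NEt, N-methylpyrrolidinone, CH2Cl2, 0 °C; then 8, −78 to 0 °C
Reagents that add atoms: none
Why: Crimmins-type titanium syn-aldol, in which the (Z)-enolate 12, with N-methylpyrrolidinone filling the free site on titanium, reacts through a non-chelated Zimmerman–Traxler chair whose open face is fixed by the (S)-benzyl auxiliary; this sets C6 and C7 as the syn pair, in the anti-Felkin sense that (Z)-enolates prefer with α-branched aldehydes, while the hindered tertiary 4-OH should stay a spectator toward the non-basic enolate used in excess.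

Step 7
Reactants: 13 syn-aldol adduct
Product: 14 4α,6α-bis(triethylsilyl) ether of 13
Conditions: Et3SiOTf (3 equiv), 2,6-lutidine, CH2Cl2, −78 to 0 °C
Reagents that add atoms: triethylsilyl triflate, CC[Si](CC)(CC)OS(=O)(=O)C(F)(F)F
Why: Silyl triflate silylation covers the secondary 6-OH and the tertiary 4-OH in one operation, which blocks retro-aldol, δ-lactol formation between 4-OH and C8, and consumption of the aluminium reagents in steps 8 and 9.

Step 8
Reactants: 14 bis-silyl ether
Product: 15 (2S,3R)-2-isopropyl-3-(triethylsilyloxy)-3-(ring A)propanal (C8 aldehyde; 3β-OAc, 4α-OTES, 6α-OTES)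
Conditions: i-Bu2AlH (1.2 equiv), CH2Cl2, −78 °C; aq. potassium sodium tartrate
Reagents that add atoms: none
Why: Partial reduction of the strongly activated, twisted N-acyl thiazolidinethione to a stable tetrahedral aluminate that collapses to the aldehyde on work-up; the hindered C3 acetate reacts more slowly, and any acetate lost here is restored in step 11.

Step 9
Reactants: 15 C8 aldehyde
Product: 16 3β-acetoxy-4α,6α-bis(triethylsilyloxy)-1βH,5αH-guai-10(14)-en-8α-ol
Conditions: Me2AlCl (2 equiv), CH2Cl2 (high dilution), −78 to −20 °C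
Reagents that add atoms: none
Why: Type 2 intramolecular carbonyl-ene reaction (the 6-methylhept-6-enal to 3-methylenecycloheptanol pattern), in which the isopropenyl CH2 (it becomes C9) attacks the aluminium-activated C8 aldehyde while a methyl hydrogen passes to oxygen (the methyl becomes C14H2=); a chair-like transition state on the trans-disubstituted ring A, with C6–OTES and C7–i-Pr pseudo-equatorial and the new bond anti to i-Pr, should place the C8 oxygen on the α face.

Step 10
Reactants: 16 ene product
Product: 17 3β-acetoxy-1βH,5αH-guai-10(14)-ene-4α,6α,8α-triol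
Conditions: HF·pyridine, pyridine/THF, 0 °C to rt
Reagents that add atoms: none
Why: Fluoride-driven cleavage of both triethylsilyl ethers under buffered conditions that leave the acetate, the tertiary alcohol and the exocyclic alkene intact.

Step 11
Reactants: 17 triol monoacetate
Product: 18 (1S,3S,4S,5S,6S,7R,8S)-3,6,8-triacetoxyguai-10(14)-en-4-ol (target)
Conditions: Ac2O, pyridine, DMAP (cat.), CH2Cl2, 0 °C to rt
Reagents that add atoms: acetic anhydride, CC(=O)OC(C)=O
Why: Chemoselective esterification, in which the two secondary alcohols (C6, C8) are acetylated while the hindered tertiary 4-OH does not react under these mild conditions and no stereocenter is touched.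

Compound list
1 | (R)-(−)-carvone | CC(=C)[C@H]1CC(=O)C(C)=CC1 | starting material
2 | carvone oxide, (1R,4R,6R)-1-methyl-4-(prop-1-en-2-yl)-7-oxabicyclo[4.1.0]heptan-2-one | CC(=C)[C@H]1CC(=O)[C@]2(C)O[C@@H]2C1 | intermediate
3 | lithium 3β-alkoxide of reduced 2 (O cis to oxirane, trans to isopropenyl) | CC(=C)[C@H]1C[C@H]([O-])[C@]2(C)O[C@@H]2C1.[Li+] | intermediate (not isolated)
4 | epoxy acetate: 1-methyl-4-(prop-1-en-2-yl)-7-oxabicyclo[4.1.0]heptan-2-yl acetate, OAc cis to oxirane O, trans to isopropenyl | CC(=C)[C@H]1C[C@H](OC(C)=O)[C@]2(C)O[C@@H]2C1 | intermediate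
5 | trans-diaxial diol: 2,3-dihydroxy-2-methyl-5-(prop-1-en-2-yl)cyclohexyl acetate (4α-OH, 6β-OH) | CC(=C)[C@H]1C[C@H](OC(C)=O)[C@@](C)(O)[C@H](O)C1 | intermediate (not isolated)
6 | (3S,5S)-5-acetoxy-6-oxo-3-(prop-1-en-2-yl)heptanal | CC(=O)[C@@H](OC(C)=O)C[C@@H](CC=O)C(C)=C | intermediate
7 | (E)-enamine of 6 (at C6) with D-proline | CC(=O)[C@@H](OC(C)=O)C[C@@H](/C=C/N1CCC[C@@H]1C(O)=O)C(C)=C | intermediate (not isolated)
8 | (1S,2S,3R,4S)-3-formyl-2-hydroxy-2-methyl-4-(prop-1-en-2-yl)cyclopentyl acetate | CC(=C)[C@H]1C[C@H](OC(C)=O)[C@@](C)(O)[C@@H]1C=O | intermediate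
9 | (S)-4-benzyl-1,3-thiazolidine-2-thione | S=C1N[C@@H](Cc2ccccc2)CS1 | starting material
10 | 3-methylbutanoyl chloride | CC(C)CC(Cl)=O | starting material
11 | (S)-4-benzyl-3-(3-methylbutanoyl)-1,3-thiazolidine-2-thione | CC(C)CC(=O)N1[C@@H](Cc2ccccc2)CSC1=S | intermediate
12 | trichlorotitanium (Z)-enolate of 11 | CC(C)/C=C(\O[Ti](Cl)(Cl)Cl)N1[C@@H](Cc2ccccc2)CSC1=S | intermediate (not isolated)
13 | syn-aldol adduct (6R,7S), N-acyl thiazolidinethione, free 4-OH and 6-OH | CC(=C)[C@H]1C[C@H](OC(C)=O)[C@@](C)(O)[C@@H]1[C@@H](O)[C@H](C(C)C)C(=O)N2[C@@H](Cc3ccccc3)CSC2=S | intermediate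
14 | 4,6-bis(triethylsilyl) ether of 13 | CC(=C)[C@H]1C[C@H](OC(C)=O)[C@@](C)(O[Si](CC)(CC)CC)[C@@H]1[C@@H](O[Si](CC)(CC)CC)[C@H](C(C)C)C(=O)N2[C@@H](Cc3ccccc3)CSC2=S | intermediate
15 | C8 aldehyde (3β-OAc, 4α-OTES, 6α-OTES, 7β-i-Pr) | CC(=C)[C@H]1C[C@H](OC(C)=O)[C@@](C)(O[Si](CC)(CC)CC)[C@@H]1[C@@H](O[Si](CC)(CC)CC)[C@H](C(C)C)C=O | intermediate
16 | 3β-acetoxy-4α,6α-bis(triethylsilyloxy)-1βH,5αH-guai-10(14)-en-8α-ol | C=C1C[C@H](O)[C@@H](C(C)C)[C@H](O[Si](CC)(CC)CC)[C@@H]2[C@@H]1C[C@H](OC(C)=O)[C@@]2(C)O[Si](CC)(CC)CC | intermediate
17 | 3β-acetoxy-1βH,5αH-guai-10(14)-ene-4α,6α,8α-triol | C=C1C[C@H](O)[C@@H](C(C)C)[C@H](O)[C@@H]2[C@@H]1C[C@H](OC(C)=O)[C@@]2(C)O | intermediate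
18 | (1S,3S,4S,5S,6S,7R,8S)-3,6,8-triacetoxyguai-10(14)-en-4-ol | C=C1C[C@H](OC(C)=O)[C@@H](C(C)C)[C@H](OC(C)=O)[C@@H]2[C@@H]1C[C@H](OC(C)=O)[C@@]2(C)O | target

Total step count: 11. Longest linear sequence: 10 (steps 1–4 and 6–11).

Steps most likely to fail

Step 4 (key aldol addition). The ketol may lose water under amine catalysis. The C4 configuration may also erode through retro-aldol equilibration toward the epimer that has the methyl group trans to its neighbours. The fallback sets out from 6 and returns at 8, and it accepts the dehydration. Piperidinium acetate in toluene drives 6 by aldol condensation (the same C4–C5 bond) to the conjugated cyclopentenecarbaldehyde F1. Nucleophilic epoxidation (t-BuOOH, DBU, CH2Cl2) then brings oxygen to C4 from the α face, anti to the C3 acetoxy group, and gives the 4α,5α-epoxy aldehyde F2. Cp2TiCl (trivalent titanium, made from Cp2TiCl2 and Zn) in THF/MeOH cleaves the C5–O bond next to the formyl group. Protonation of the resulting titanium enolate gives 8, with the 4α-OH kept from the oxirane and the epimerisable C5 settling trans to the isopropenyl group.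

Step 9 (ring B closure). Three things may go wrong: poor facial selectivity at C8 in the flexible seven-membered transition state, methyl transfer from aluminium to the hindered aldehyde, or intermolecular reaction. The fallback sets out from 15 and returns at 16. It replaces the pericyclic closure by a polar organometallic one. Selenium-catalysed ene-type allylic chlorination (NCS, PhSeCl cat., CH2Cl2) converts the isopropenyl group into the 2-(chloromethyl)allyl aldehyde F3. CrCl2 (divalent chromium) with LiI in THF at high dilution then forms the allylchromium species, which adds intramolecularly to the C8 aldehyde (Nozaki–Hiyama allylation). Both allyl termini are CH2 groups, so the same exocyclic methylene alcohol 16 results.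

Step 6 (fragment union). The unprotected ketol aldehyde may undergo β-elimination or retro-aldol cleavage on contact with the Lewis-acidic enolate and amine. The free hydroxyl may also interfere with the titanium coordination sphere and lower the facial control. The fallback sets out from 8 and returns at 15. The tertiary alcohol is masked first (Et3SiOTf, 2,6-lutidine) to give the 4-O-triethylsilyl aldehyde F4. A boron-mediated Evans syn-aldol (Bu2BOTf, Et3N, commercial (S)-4-benzyl-3-(3-methylbutanoyl)oxazolidin-2-one), whose boron has no spare coordination site, gives the oxazolidinone syn-aldol adduct F5. Silylation gives its 6-O-triethylsilyl ether F6. LiBH4 in Et2O/H2O at 0 °C removes the auxiliary to give the primary alcohol F7, and Dess–Martin oxidation gives 15.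

Further compounds
F1 | step 4 | cyclopentenecarbaldehyde (C4=C5 enal; 3β-OAc, C1 unchanged) | CC(=C)[C@H]1C[C@H](OC(C)=O)C(C)=C1C=O
F2 | step 4 | 4α,5α-epoxy aldehyde | CC(=C)[C@H]1C[C@H](OC(C)=O)[C@@]2(C)O[C@@]12C=O
F3 | step 9 | 2-(chloromethyl)allyl aldehyde (15 with C10(=CH2)CH2Cl) | ClCC(=C)[C@H]1C[C@H](OC(C)=O)[C@@](C)(O[Si](CC)(CC)CC)[C@@H]1[C@@H](O[Si](CC)(CC)CC)[C@H](C(C)C)C=O
F4 | step 6 | 4-O-triethylsilyl aldehyde (silyl ether of 8) | CC(=C)[C@H]1C[C@H](OC(C)=O)[C@@](C)(O[Si](CC)(CC)CC)[C@@H]1C=O
F5 | step 6 | oxazolidinone syn-aldol adduct (6R,7S) | CC(=C)[C@H]1C[C@H](OC(C)=O)[C@@](C)(O[Si](CC)(CC)CC)[C@@H]1[C@@H](O)[C@H](C(C)C)C(=O)N2[C@@H](Cc3ccccc3)COC2=O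
F6 | step 6 | 6-O-triethylsilyl ether of F5 | CC(=C)[C@H]1C[C@H](OC(C)=O)[C@@](C)(O[Si](CC)(CC)CC)[C@@H]1[C@@H](O[Si](CC)(CC)CC)[C@H](C(C)C)C(=O)N2[C@@H](Cc3ccccc3)COC2=O
F7 | step 6 | primary C8 alcohol | CC(=C)[C@H]1C[C@H](OC(C)=O)[C@@](C)(O[Si](CC)(CC)CC)[C@@H]1[C@@H](O[Si](CC)(CC)CC)[C@H](C(C)C)CO
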